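**Plan**

1. Retrosynthesis: the quinone is cut back to a hydroquinone dimethyl ether; the exocyclic C=C of the lactone is cut (Still–Gennari olefination) into a chromene aldehyde and a 3-phosphono-δ-lactone; the lactone is cut at its ring CH2–CH2 bond (C4–C5).
2. The chromene is cut at O1–C8a and at C4–C4a back to (R)-linalool and a bromo-iodo arene; the side chain is cut at the allylic CH2–CH2 bond beside the E-alkene.
3. Forward, lactone fragment: (R)-glycerate acetonide, iodo diol, phosphonoacetate ester, phosphonoacrylate, then 6-endo radical closure of the δ-lactone ring.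
4. Forward, chromene fragment: hydroboration/Suzuki coupling of linalool, Pd C–O closure to the chroman, DDQ to the 2H-chromene, chain extension to the aldehyde; then olefination joins the fragments and oxidation gives the quinone.
5. Stereochemistry: lactone C6 comes from the glycerate, chromene C2 from linalool (no bond to it is broken), the E-alkene from the E-methyl of linalool's isopropylidene group, the Z-alkylidene from the Still–Gennari step.
6. Enabling feature: in the six-membered lactone ring, C4 is β to the lactone carbonyl and can be the free CH2 end of a C3=C4 acrylate activated by a phosphonate on C3, while C5, next to the acyloxy-bearing C6, can be a primary radical; the phosphonate then serves the olefination.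

Key step: step 6

Assumption: commercial (R)-(−)-linalool of high enantiomeric purity is used, and bis(2,2,2-trifluoroethyl)phosphonoacetic acid and acetaldehyde N-tert-butylimine are taken as purchasable reagents.

**Route**

Step 1
Reactants: 1 methyl (R)-2,2-dimethyl-1,3-dioxolane-4-carboxylate
Product: 3 (R)-2-(2,2-dimethyl-1,3-dioxolan-4-yl)propan-2-ol, via methyl ketone 2 (not isolated)
Conditions: MeMgBr (2.5 equiv), THF, 0 °C to rt; aq NH4Cl
Reagents that add atoms: methylmagnesium bromide, C[Mg]Br
Why: Double Grignard addition to the ester gives the tertiary carbinol, and the dioxolane stereocentre (the future lactone C6) should survive because the intermediate ketone is consumed faster than it is enolised.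

Step 2
Reactants: 3 (R)-2-(2,2-dimethyl-1,3-dioxolan-4-yl)propan-2-ol
Product: 4 (R)-3-methylbutane-1,2,3-triol
Conditions: AcOH/H2O (4:1), 40 °C; evaporation
Reagents that add atoms: none
Why: Acid-catalysed acetal hydrolysis frees the 1,2-diol without touching the stereocentre.

Step 3
Reactants: 4 (R)-3-methylbutane-1,2,3-triol
Product: 5 (S)-1-iodo-3-methylbutane-2,3-diol
Conditions: I2, PPh3, imidazole, MeCN/THF, 0 °C to rt
Reagents that add atoms: iodine, II
Why: Appel-type iodination goes through an alkoxyphosphonium ion that only the unhindered primary hydroxyl forms readily; the descriptor changes to S only because CH2I now outranks the carbinol carbon.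

Step 4
Reactants: 5 (S)-1-iodo-3-methylbutane-2,3-diol; 6 bis(2,2,2-trifluoroethyl)phosphonoacetic acid
Product: 7 (S)-3-hydroxy-1-iodo-3-methylbutan-2-yl 2-[bis(2,2,2-trifluoroethoxy)phosphoryl]acetate
Conditions: DCC, DMAP (5 mol%), CH2Cl2, 0 °C
Reagents that add atoms: none
Why: Steglich esterification should acylate the secondary hydroxyl and leave the much more hindered tertiary one free.

Step 5
Reactants: 7 (S)-3-hydroxy-1-iodo-3-methylbutan-2-yl 2-[bis(2,2,2-trifluoroethoxy)phosphoryl]acetate
Product: 10 (S)-3-hydroxy-1-iodo-3-methylbutan-2-yl 2-[bis(2,2,2-trifluoroethoxy)phosphoryl]acrylate, via Mannich base 8 (not isolated), via trimethylammonium iodide 9 (not isolated)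
Conditions: CH2=NMe2+ I− (1.3 equiv), i-Pr2NEt, LiCl, MeCN, −20 °C; then MeI, rt; then aq NaHCO3
Reagents that add atoms: N,N-dimethylmethyleneiminium iodide, C=[N+](C)C.[I-]
Why: Mannich aminomethylation of the soft-enolised phosphonoacetate, N-methylation and E1cB loss of trimethylamine is the standard α-methylenation of an active methylene compound, and it keeps the phosphonate that an aldol route with formaldehyde would expel.

Step 6
Reactants: 10 (S)-3-hydroxy-1-iodo-3-methylbutan-2-yl 2-[bis(2,2,2-trifluoroethoxy)phosphoryl]acrylate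
Product: 11 (6R)-3-[bis(2,2,2-trifluoroethoxy)phosphoryl]-6-(2-hydroxypropan-2-yl)oxan-2-one (mixture of C3 epimers)
Conditions: (Me3Si)3SiH (1.3 equiv) and AIBN (0.3 equiv) added over 8 h, benzene (0.005 M), 80 °C
Reagents that add atoms: none
Why: Proposed new method: the silyl radical abstracts iodine from C5, the nucleophilic primary radical adds to C4, the unsubstituted end of the electron-poor phosphonoacrylate, and the C3 radical, stabilised by both the ester and the phosphonate, takes hydrogen from the silane. The closest known reactions are the intermolecular Giese addition of alkyl iodides to doubly activated acrylates and the endo-mode radical macrolactonisation of iodoalkyl acrylates. The δ-lactone ring closes in the 6-endo-trig mode through the s-cis rotamer of the ester, and 5-exo attack at C3 is not expected because it would give an unstabilised primary radical at a fully substituted carbon. No stereocentre is set under control: C6 comes unchanged from 1, and C3 forms as a mixture of epimers that is erased in step 14. The step needs ring closure to beat reduction of the C5 radical and its 1,2-acyloxy shift; high dilution with slow silane addition, the doubly activated acceptor and the fact that iodine abstraction is far faster than silyl addition to the acrylate should secure this.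

Step 7
Reactants: 12 1-bromo-2,5-dimethoxy-4-methylbenzene
Product: 14 1-bromo-2-iodo-3,6-dimethoxy-4-methylbenzene, via aryllithium 13 (not isolated)
Conditions: LiN(i-Pr)2, THF, −78 °C; then I2, −78 °C
Reagents that add atoms: iodine, II
Why: Directed ortho-lithiation removes the C–H flanked by OMe and Br, the most acidic one, at a temperature where neither Br/Li exchange nor aryne formation should compete, and iodine quench gives the 1,2-dihalide.

Step 8
Reactants: 15 (R)-linalool; 14 1-bromo-2-iodo-3,6-dimethoxy-4-methylbenzene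
Product: 17 (R)-1-(2-bromo-3,6-dimethoxy-5-methylphenyl)-3,7-dimethyloct-6-en-3-ol, via alkyl-9-BBN adduct 16 (not isolated)
Conditions: 9-BBN (1.5 equiv), THF, 0 °C to rt; then 14, PdCl2(dppf) (5 mol%), 3 M aq NaOH, THF, 60 °C
Reagents that add atoms: none
Why: Hydroboration/B-alkyl Suzuki–Miyaura coupling: 9-BBN adds anti-Markovnikov to the monosubstituted vinyl group only, and zerovalent palladium inserts into C–I much faster than into C–Br, so the bromide is kept for step 9 and the carbinol stereocentre is untouched.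

Step 9
Reactants: 17 (R)-1-(2-bromo-3,6-dimethoxy-5-methylphenyl)-3,7-dimethyloct-6-en-3-ol
Product: 18 (R)-5,8-dimethoxy-2,6-dimethyl-2-(4-methylpent-3-en-1-yl)chromane
Conditions: Pd(OAc)2 (5 mol%), 2-(di-tert-butylphosphino)-1,1'-binaphthyl (6 mol%), Cs2CO3, toluene, 80 °C
Reagents that add atoms: none
Why: Intramolecular Buchwald–Hartwig etherification closes the chroman ring by C–O reductive elimination; the tertiary alkoxide has no hydrogen for β-hydride elimination and no bond to the stereocentre changes.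

Step 10
Reactants: 18 (R)-5,8-dimethoxy-2,6-dimethyl-2-(4-methylpent-3-en-1-yl)chromane
Product: 19 (R)-5,8-dimethoxy-2,6-dimethyl-2-(4-methylpent-3-en-1-yl)-2H-chromene
Conditions: DDQ (1.3 equiv), 1,4-dioxane, 90 °C
Reagents that add atoms: none
Why: DDQ dehydrogenation: hydride abstraction from benzylic C4, whose cation is stabilised by the ortho methoxy group and the ring oxygen, then loss of H from C3, as known for alkoxy-2,2-dialkylchromans.

Step 11
Reactants: 19 (R)-5,8-dimethoxy-2,6-dimethyl-2-(4-methylpent-3-en-1-yl)-2H-chromene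
Product: 20 (E)-5-[(R)-5,8-dimethoxy-2,6-dimethyl-2H-chromen-2-yl]-2-methylpent-2-en-1-ol
Conditions: SeO2 (0.3 equiv), t-BuOOH (3 equiv), salicylic acid (0.1 equiv), CH2Cl2, rt
Reagents that add atoms: tert-butyl hydroperoxide, CC(C)(C)OO
Why: SeO2-catalysed allylic (Riley) oxidation by ene reaction and [2,3]-shift attacks the E-methyl of the terminal isopropylidene group, which fixes the E geometry of the new allylic alcohol.

Step 12
Reactants: 20 (E)-5-[(R)-5,8-dimethoxy-2,6-dimethyl-2H-chromen-2-yl]-2-methylpent-2-en-1-ol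
Product: 21 (R)-2-[(E)-5-bromo-4-methylpent-3-en-1-yl]-5,8-dimethoxy-2,6-dimethyl-2H-chromene
Conditions: CBr4, PPh3, CH2Cl2, 0 °C
Reagents that add atoms: carbon tetrabromide, BrC(Br)(Br)Br
Why: Appel bromination converts the primary allylic alcohol to the bromide by SN2 displacement of the alkoxyphosphonium group, without allylic transposition or loss of alkene geometry.

Step 13
Reactants: 21 (R)-2-[(E)-5-bromo-4-methylpent-3-en-1-yl]-5,8-dimethoxy-2,6-dimethyl-2H-chromene; 22 acetaldehyde N-tert-butylimine
Product: 25 (E)-7-[(R)-5,8-dimethoxy-2,6-dimethyl-2H-chromen-2-yl]-4-methylhept-4-enal, via lithiated imine 23 (not isolated), via alkylated imine 24 (not isolated)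
Conditions: 22, LiN(i-Pr)2, THF, −78 to 0 °C; then 21, −78 °C to rt; then aq tartaric acid, 0 °C
Reagents that add atoms: water, O
Why: Aza-enolate (metalated imine) alkylation at the primary allylic carbon adds the two-carbon aldehyde unit by SN2, and mild acid hydrolysis of the imine frees the aldehyde.

Step 14
Reactants: 11 (6R)-3-[bis(2,2,2-trifluoroethoxy)phosphoryl]-6-(2-hydroxypropan-2-yl)oxan-2-one; 25 (E)-7-[(R)-5,8-dimethoxy-2,6-dimethyl-2H-chromen-2-yl]-4-methylhept-4-enal
Product: 27 (3Z,6R)-3-{(4E)-7-[(2R)-5,8-dimethoxy-2,6-dimethyl-2H-chromen-2-yl]-4-methylhept-4-en-1-ylidene}-6-(2-hydroxypropan-2-yl)oxan-2-one, via potassium phosphonate 26 (not isolated)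
Conditions: KN(SiMe3)2 (1.05 equiv), 18-crown-6 (3 equiv), THF, −78 °C; then 25, −78 °C
Reagents that add atoms: none
Why: Still–Gennari olefination: the electron-poor bis(trifluoroethyl) phosphonate makes elimination from the kinetic adduct fast, which with α-substituted phosphonoacetates places the aldehyde chain cis to the carbonyl, here the Z-alkylidene lactone with the ring CH2 acting as the α-substituent.

Step 15
Reactants: 27 (3Z,6R)-3-{(4E)-7-[(2R)-5,8-dimethoxy-2,6-dimethyl-2H-chromen-2-yl]-4-methylhept-4-en-1-ylidene}-6-(2-hydroxypropan-2-yl)oxan-2-one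
Product: 28 (2R)-2-{(3E,7Z)-7-[(6R)-6-(2-hydroxypropan-2-yl)-2-oxooxan-3-ylidene]-4-methylhept-3-en-1-yl}-2,6-dimethyl-2H-chromene-5,8-dione
Conditions: (NH4)2Ce(NO3)6 (2.5 equiv), MeCN/H2O (2:1), 0 °C, 10 min
Reagents that add atoms: water, O
Why: Oxidative demethylation of the 1,4-dimethoxyarene by tetravalent cerium (arene radical cation, water addition, loss of methanol) should give the para-quinone quickly at 0 °C, leaving the alkenes, the lactone and the tertiary alcohol intact.

**Compound list**

1 | methyl (R)-2,2-dimethyl-1,3-dioxolane-4-carboxylate | CC1(C)OC[C@@H](O1)C(=O)OC | starting material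
2 | (R)-1-(2,2-dimethyl-1,3-dioxolan-4-yl)ethan-1-one | CC1(C)OC[C@@H](O1)C(C)=O | intermediate
3 | (R)-2-(2,2-dimethyl-1,3-dioxolan-4-yl)propan-2-ol | CC1(C)OC[C@@H](O1)C(C)(C)O | intermediate
4 | (R)-3-methylbutane-1,2,3-triol | OC[C@@H](O)C(C)(C)O | intermediate
5 | (S)-1-iodo-3-methylbutane-2,3-diol | IC[C@@H](O)C(C)(C)O | intermediate
6 | bis(2,2,2-trifluoroethyl)phosphonoacetic acid | OC(=O)CP(=O)(OCC(F)(F)F)OCC(F)(F)F | starting material
7 | (S)-3-hydroxy-1-iodo-3-methylbutan-2-yl 2-[bis(2,2,2-trifluoroethoxy)phosphoryl]acetate | IC[C@@H](OC(=O)CP(=O)(OCC(F)(F)F)OCC(F)(F)F)C(C)(C)O | intermediate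
8 | (S)-3-hydroxy-1-iodo-3-methylbutan-2-yl 2-[bis(2,2,2-trifluoroethoxy)phosphoryl]-3-(dimethylamino)propanoate | IC[C@@H](OC(=O)C(CN(C)C)P(=O)(OCC(F)(F)F)OCC(F)(F)F)C(C)(C)O | intermediate
9 | trimethylammonium iodide derived from 8 by N-methylation | IC[C@@H](OC(=O)C(C[N+](C)(C)C)P(=O)(OCC(F)(F)F)OCC(F)(F)F)C(C)(C)O.[I-] | intermediate
10 | (S)-3-hydroxy-1-iodo-3-methylbutan-2-yl 2-[bis(2,2,2-trifluoroethoxy)phosphoryl]acrylate | IC[C@@H](OC(=O)C(=C)P(=O)(OCC(F)(F)F)OCC(F)(F)F)C(C)(C)O | intermediate
11 | (6R)-3-[bis(2,2,2-trifluoroethoxy)phosphoryl]-6-(2-hydroxypropan-2-yl)oxan-2-one | O=C1O[C@H](CCC1P(=O)(OCC(F)(F)F)OCC(F)(F)F)C(C)(C)O | intermediate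
12 | 1-bromo-2,5-dimethoxy-4-methylbenzene | Cc1cc(OC)c(Br)cc1OC | starting material
13 | (2-bromo-3,6-dimethoxy-5-methylphenyl)lithium | Cc1cc(OC)c(Br)c([Li])c1OC | intermediate
14 | 1-bromo-2-iodo-3,6-dimethoxy-4-methylbenzene | Cc1cc(OC)c(Br)c(I)c1OC | intermediate
15 | (R)-linalool, (R)-3,7-dimethylocta-1,6-dien-3-ol | CC(C)=CCC[C@@](C)(O)C=C | starting material
16 | (S)-1-(9-borabicyclo[3.3.1]nonan-9-yl)-3,7-dimethyloct-6-en-3-ol | CC(C)=CCC[C@@](C)(O)CCB1C2CCCC1CCC2 | intermediate
17 | (R)-1-(2-bromo-3,6-dimethoxy-5-methylphenyl)-3,7-dimethyloct-6-en-3-ol | Cc1cc(OC)c(Br)c(CC[C@](C)(O)CCC=C(C)C)c1OC | intermediate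
18 | (R)-5,8-dimethoxy-2,6-dimethyl-2-(4-methylpent-3-en-1-yl)chromane | Cc1cc(OC)c2c(CC[C@@](C)(CCC=C(C)C)O2)c1OC | intermediate
19 | (R)-5,8-dimethoxy-2,6-dimethyl-2-(4-methylpent-3-en-1-yl)-2H-chromene | Cc1cc(OC)c2c(C=C[C@@](C)(CCC=C(C)C)O2)c1OC | intermediate
20 | (E)-5-[(R)-5,8-dimethoxy-2,6-dimethyl-2H-chromen-2-yl]-2-methylpent-2-en-1-ol | Cc1cc(OC)c2c(C=C[C@@](C)(CC/C=C(\C)CO)O2)c1OC | intermediate
21 | (R)-2-[(E)-5-bromo-4-methylpent-3-en-1-yl]-5,8-dimethoxy-2,6-dimethyl-2H-chromene | Cc1cc(OC)c2c(C=C[C@@](C)(CC/C=C(\C)CBr)O2)c1OC | intermediate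
22 | acetaldehyde N-tert-butylimine | CC=NC(C)(C)C | starting material
23 | lithiated acetaldehyde N-tert-butylimine | [Li]CC=NC(C)(C)C | intermediate
24 | N-tert-butylimine of aldehyde 25 | Cc1cc(OC)c2c(C=C[C@@](C)(CC/C=C(\C)CCC=NC(C)(C)C)O2)c1OC | intermediate
25 | (E)-7-[(R)-5,8-dimethoxy-2,6-dimethyl-2H-chromen-2-yl]-4-methylhept-4-enal | Cc1cc(OC)c2c(C=C[C@@](C)(CC/C=C(\C)CCC=O)O2)c1OC | intermediate
26 | potassium enolate of phosphono lactone 11 | [K+].[O-]C1=C(CC[C@@H](O1)C(C)(C)O)P(=O)(OCC(F)(F)F)OCC(F)(F)F | intermediate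
27 | (3Z,6R)-3-{(4E)-7-[(2R)-5,8-dimethoxy-2,6-dimethyl-2H-chromen-2-yl]-4-methylhept-4-en-1-ylidene}-6-(2-hydroxypropan-2-yl)oxan-2-one | Cc1cc(OC)c2c(C=C[C@@](C)(CC/C=C(\C)CC/C=C3/CC[C@H](C(C)(C)O)OC3=O)O2)c1OC | intermediate
28 | (2R)-2-{(3E,7Z)-7-[(6R)-6-(2-hydroxypropan-2-yl)-2-oxooxan-3-ylidene]-4-methylhept-3-en-1-yl}-2,6-dimethyl-2H-chromene-5,8-dione | CC1=CC(=O)C2=C(C=C[C@@](C)(CC/C=C(\C)CC/C=C3/CC[C@H](C(C)(C)O)OC3=O)O2)C1=O | target

**Count and risks**

Total steps: 15. Longest linear sequence: 9 steps (steps 7 to 15, from arene 12 to target 28).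

Steps most likely to fail:

1. Step 6 (proposed new method). The primary radical may be reduced, or its acyloxy group may migrate, before the endo closure, because the ester tether spends most of its time in the rotamer that cannot cyclise. The fallback uses known chemistry, sets out from 5 and comes back at 11. Commercial methyl bis(2,2,2-trifluoroethyl)phosphonoacetate is methylenated as in step 5 to methyl 2-[bis(2,2,2-trifluoroethoxy)phosphoryl]acrylate F1. Intermolecular Giese addition of the radical from 5 ((Me3Si)3SiH, AIBN, excess F1) should give methyl (5R)-2-[bis(2,2,2-trifluoroethoxy)phosphoryl]-5,6-dihydroxy-6-methylheptanoate F2. Acid-catalysed lactonisation of its secondary hydroxyl (pyridinium tosylate, toluene, 60 °C) then gives 11, so the ring closes at the ester C–O bond and no tether rotamer is involved.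

2. Step 5. The phosphonate enolate may alkylate the neighbouring CH2I carbon (a 5-exo-tet closure to a γ-lactone) before it meets the iminium salt. The fallback sets out from 6 and 5 and comes back at 10. Acid 6 is converted with tert-butyl 2,2,2-trichloroacetimidate into tert-butyl 2-[bis(2,2,2-trifluoroethoxy)phosphoryl]acetate F3, which is methylenated in the absence of any alkyl iodide to tert-butyl 2-[bis(2,2,2-trifluoroethoxy)phosphoryl]acrylate F4. CF3CO2H frees 2-[bis(2,2,2-trifluoroethoxy)phosphoryl]acrylic acid F5, which is esterified with 5 (DCC, no DMAP) to give 10 without any base in the presence of the iodide.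

3. Step 14. Facial and geometric selectivity may be poor with the cyclic phosphonate, giving too much of the E-alkylidene isomer. The fallback sets out from 25 and comes back at 27, and sets the geometry by a sigmatropic step instead. Morita–Baylis–Hillman reaction of 25 with methyl acrylate (DABCO) gives methyl (6E)-9-[(R)-5,8-dimethoxy-2,6-dimethyl-2H-chromen-2-yl]-3-hydroxy-6-methyl-2-methylidenenon-6-enoate F6. Commercial 3-hydroxy-3-methylbutan-2-one is ketalised with trimethyl orthoformate to 3,3-dimethoxy-2-methylbutan-2-ol F7. Heating F6 with F7 and catalytic 2,4-dinitrophenol (toluene, 110 °C) brings about a ketal Claisen rearrangement through a chair with the chain equatorial, which should give methyl (2Z,6E)-9-[(R)-5,8-dimethoxy-2,6-dimethyl-2H-chromen-2-yl]-2-(4-hydroxy-4-methyl-3-oxopentyl)-6-methylnona-2,6-dienoate F8 with the chain cis to the ester. Corey–Bakshi–Shibata reduction ((S)-2-methyl-oxazaborolidine, BH3·SMe2; the hydroxy-isopropyl group as the large group) should give methyl (2Z,6E)-9-[(R)-5,8-dimethoxy-2,6-dimethyl-2H-chromen-2-yl]-2-[(3R)-3,4-dihydroxy-4-methylpentyl]-6-methylnona-2,6-dienoate F9, and mild acid closes the lactone to 27.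

**Further compounds**

F1 | step 6 | methyl 2-[bis(2,2,2-trifluoroethoxy)phosphoryl]acrylate | COC(=O)C(=C)P(=O)(OCC(F)(F)F)OCC(F)(F)F
F2 | step 6 | methyl (5R)-2-[bis(2,2,2-trifluoroethoxy)phosphoryl]-5,6-dihydroxy-6-methylheptanoate | COC(=O)C(CC[C@@H](O)C(C)(C)O)P(=O)(OCC(F)(F)F)OCC(F)(F)F
F3 | step 5 | tert-butyl 2-[bis(2,2,2-trifluoroethoxy)phosphoryl]acetate | CC(C)(C)OC(=O)CP(=O)(OCC(F)(F)F)OCC(F)(F)F
F4 | step 5 | tert-butyl 2-[bis(2,2,2-trifluoroethoxy)phosphoryl]acrylate | CC(C)(C)OC(=O)C(=C)P(=O)(OCC(F)(F)F)OCC(F)(F)F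
F5 | step 5 | 2-[bis(2,2,2-trifluoroethoxy)phosphoryl]acrylic acid | OC(=O)C(=C)P(=O)(OCC(F)(F)F)OCC(F)(F)F
F6 | step 14 | methyl (6E)-9-[(R)-5,8-dimethoxy-2,6-dimethyl-2H-chromen-2-yl]-3-hydroxy-6-methyl-2-methylidenenon-6-enoate | Cc1cc(OC)c2c(C=C[C@@](C)(CC/C=C(\C)CCC(O)C(=C)C(=O)OC)O2)c1OC
F7 | step 14 | 3,3-dimethoxy-2-methylbutan-2-ol | COC(C)(OC)C(C)(C)O
F8 | step 14 | methyl (2Z,6E)-9-[(R)-5,8-dimethoxy-2,6-dimethyl-2H-chromen-2-yl]-2-(4-hydroxy-4-methyl-3-oxopentyl)-6-methylnona-2,6-dienoate | Cc1cc(OC)c2c(C=C[C@@](C)(CC/C=C(\C)CC/C=C(/CCC(=O)C(C)(C)O)C(=O)OC)O2)c1OC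
F9 | step 14 | methyl (2Z,6E)-9-[(R)-5,8-dimethoxy-2,6-dimethyl-2H-chromen-2-yl]-2-[(3R)-3,4-dihydroxy-4-methylpentyl]-6-methylnona-2,6-dienoate | Cc1cc(OC)c2c(C=C[C@@](C)(CC/C=C(\C)CC/C=C(/CC[C@@H](O)C(C)(C)O)C(=O)OC)O2)c1OC
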